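**Assumption:** the (R,R) antipode of the TADDOL-derived phenylphosphonite ligand is taken to give the (R)-bis(boronate) from a 1-alkene; if the sense is the reverse, the (S,S) antipode is used.

## Retrosynthetic overview

1. Target ⇒ silyl ether of the bis(anhydride) ⇒ bis(3,4-disubstituted furan): both anhydride rings are unveiled together, last, by furan photooxygenation and chromic acid oxidation.
2. Ring B side chain ⇒ C–C bond from a bromofuran handle to (R)-1,2-epoxyhexane; the carbinol becomes the ketone in the same oxidation.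
3. Stereocentre–ring B bond ⇒ key step: ionic 1,2-shift of the secondary alkyl group from boron to a furan carbon, with retention.
4. Stereocentre and CH2–ring A bond ⇒ enantioselective 1,2-diboration of hept-1-ene, then cross-coupling of the primary C–B bond only.
5. Ring order: both rings come from 3,4-dibromofuran; the ring A furan is attached first (through its Grignard reagent), the ring B furan second (through its lithium reagent), and both are oxidised to anhydrides in one flask.

## Route

Step 1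
Reactants: 1 3,4-dibromofuran; 2 formaldehyde (monomeric gas from cracked paraformaldehyde)
Product: 5 [(4-bromofuran-3-yl)methoxy]tri(propan-2-yl)silane, via (4-bromofuran-3-yl)magnesium chloride 3 (not isolated), via chloromagnesium (4-bromofuran-3-yl)methoxide 4 (not isolated)
Conditions: i-PrMgCl·LiCl (1.05 equiv), THF, 0 °C → rt; CH2O (gas), −20 °C → rt; then TIPSOTf (1.2 equiv), 0 °C
Reagents that add atoms: triisopropylsilyl trifluoromethanesulfonate (TIPSOTf), CC(C)[Si](C(C)C)(C(C)C)OS(=O)(=O)C(F)(F)F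
Why: Bromine–magnesium exchange on 1 is helped by the neighbouring bromine and stops after one exchange, the furyl Grignard reagent adds to formaldehyde (Grignard 1,2-addition) and the magnesium alkoxide is O-silylated by the silyl triflate in the same flask; no stereocentre is formed.

Step 2
Reactants: 6 hept-1-ene; 5 [(4-bromofuran-3-yl)methoxy]tri(propan-2-yl)silane
Product: 8 tri(propan-2-yl)({4-[(2S)-2-(4,4,5,5-tetramethyl-1,3,2-dioxaborolan-2-yl)heptyl]furan-3-yl}methoxy)silane, via (2R)-heptane-1,2-diyl bis(pinacolboronate) 7 (not isolated)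
Conditions: B2pin2, Pt(dba)3 (1 mol %), (R,R)-TADDOL-derived phenylphosphonite (1.2 mol %), THF, 60 °C; then 5, Pd(OAc)2 (1 mol %), RuPhos (2-dicyclohexylphosphino-2′,6′-diisopropoxybiphenyl, 1 mol %), KOH, THF/H2O 10:1, 70 °C
Reagents that add atoms: bis(pinacolato)diboron (B2pin2), CC1(C)OB(OC1(C)C)B1OC(C)(C)C(C)(C)O1
Why: Platinum-catalysed enantioselective 1,2-diboration sets C2 of the heptane chain under ligand control (above 90% ee is usual for 1-alkenes), and the neighbouring boronate then lets only the primary C–B bond undergo Suzuki–Miyaura coupling, so the secondary boronate keeps its configuration (the descriptor changes from R in 7 to S in 8 only through the priority rules).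

Step 3
Reactants: 8 tri(propan-2-yl)({4-[(2S)-2-(4,4,5,5-tetramethyl-1,3,2-dioxaborolan-2-yl)heptyl]furan-3-yl}methoxy)silane; 1 3,4-dibromofuran
Product: 12 ({4-[(2S)-2-(4-bromofuran-3-yl)heptyl]furan-3-yl}methoxy)tri(propan-2-yl)silane, via 3-bromo-4-lithiofuran 9 (not isolated), via lithium furyl(alkyl)borate 10 (not isolated), via dibromodihydrofuranyl boronate 11 (not isolated)
Conditions: 1, n-BuLi (1.2 equiv each), THF, −78 °C; add 8, −78 °C; then NBS (1.2 equiv), THF, −78 °C → rt
Reagents that add atoms: none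
Why: Proposed new method: a 4-bromo-3-furyllithium has not been used as the aryl partner in electrophile-triggered boronate coupling; 9 adds to the boronic ester to give borate 10, NBS brominates the anionic furan at C2 (the α-carbon next to the borate-bearing carbon and the most electron-rich site, while the C4 bromine deactivates C5), the C3 cation is quenched by a 1,2-shift of the secondary alkyl group from boron to carbon with retention at the migrating carbon to give 11, and loss of bromide and the boryl group re-aromatises the ring while the C4–Br bond survives as the handle for step 4; the closest known reaction type is the enantiospecific NBS-induced 1,2-metalate coupling of secondary boronic esters with lithiated furans and thiophenes.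

Step 4
Reactants: 12 ({4-[(2S)-2-(4-bromofuran-3-yl)heptyl]furan-3-yl}methoxy)tri(propan-2-yl)silane; 13 (R)-1,2-epoxyhexane
Product: 15 (2R)-1-{4-[(2S)-1-(4-{[tri(propan-2-yl)silyloxy]methyl}furan-3-yl)heptan-2-yl]furan-3-yl}hexan-2-ol, via 3-furyllithium 14 (not isolated)
Conditions: n-BuLi, Et2O, −78 °C; then 13, BF3·OEt2, −78 °C; H2O quench
Reagents that add atoms: none
Why: Bromine–lithium exchange followed by BF3-promoted SN2 opening of the epoxide at its CH2 carbon gives the secondary alcohol; the epoxide stereocentre is untouched (it only keeps the intermediates single isomers and is erased in step 5), and the heptane stereocentre is not involved.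

Step 5
Reactants: 15 (2R)-1-{4-[(2S)-1-(4-{[tri(propan-2-yl)silyloxy]methyl}furan-3-yl)heptan-2-yl]furan-3-yl}hexan-2-ol
Product: 18 3-{(2S)-2-[2,5-dioxo-4-(2-oxohexyl)-2,5-dihydrofuran-3-yl]heptyl}-4-{[tri(propan-2-yl)silyloxy]methyl}furan-2,5-dione, via bis(endoperoxide) 16 (not isolated), via bis(hydroxybutenolide) 17 (not isolated)
Conditions: O2, hν (visible), methylene blue (cat.), acetone, −78 °C; iPr2NEt, −78 → 0 °C; then CrO3, aq. H2SO4 (Jones conditions), 0 °C
Reagents that add atoms: oxygen (O2, used as singlet oxygen), O=O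
Why: Singlet oxygen adds across each 2,5-unsubstituted furan ([4+2] cycloaddition), base opens the endoperoxides to γ-hydroxybutenolides (Kornblum–DeLaMare), and chromic acid oxidises both lactols to anhydrides and the carbinol to the ketone in the same flask (any lactol–carbinol acetal is reversible in aqueous acid), while the primary TIPS ether and the stereocentre are untouched.

Step 6
Reactants: 18 3-{(2S)-2-[2,5-dioxo-4-(2-oxohexyl)-2,5-dihydrofuran-3-yl]heptyl}-4-{[tri(propan-2-yl)silyloxy]methyl}furan-2,5-dione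
Product: 19 3-{(2S)-2-[2,5-dioxo-4-(2-oxohexyl)-2,5-dihydrofuran-3-yl]heptyl}-4-(hydroxymethyl)furan-2,5-dione (target)
Conditions: HF·pyridine, THF, 0 °C → rt
Reagents that add atoms: none
Why: Fluoride cleaves the Si–O bond (desilylation) under mildly acidic, non-basic conditions that the anhydrides, the ketone and the stereocentre (only base-labile, as a γ-position of ring B) tolerate.

## Compound list

1 | 3,4-dibromofuran | Brc1cocc1Br | starting material
2 | formaldehyde (monomeric, from cracked paraformaldehyde) | C=O | starting material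
3 | (4-bromofuran-3-yl)magnesium chloride (in solution as its LiCl complex) | Cl[Mg]c1cocc1Br | intermediate
4 | chloromagnesium (4-bromofuran-3-yl)methoxide | Cl[Mg]OCc1cocc1Br | intermediate
5 | [(4-bromofuran-3-yl)methoxy]tri(propan-2-yl)silane | CC(C)[Si](OCc1cocc1Br)(C(C)C)C(C)C | intermediate
6 | hept-1-ene | C=CCCCCC | starting material
7 | 2,2′-[(2R)-heptane-1,2-diyl]bis(4,4,5,5-tetramethyl-1,3,2-dioxaborolane) | CCCCC[C@@H](CB1OC(C)(C)C(C)(C)O1)B1OC(C)(C)C(C)(C)O1 | intermediate
8 | tri(propan-2-yl)({4-[(2S)-2-(4,4,5,5-tetramethyl-1,3,2-dioxaborolan-2-yl)heptyl]furan-3-yl}methoxy)silane | CCCCC[C@@H](Cc1cocc1CO[Si](C(C)C)(C(C)C)C(C)C)B1OC(C)(C)C(C)(C)O1 | intermediate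
9 | 3-bromo-4-lithiofuran | [Li]c1cocc1Br | intermediate
10 | lithium borate: boron carries the pinacolato group, a 4-bromofuran-3-yl group and the (2S)-1-(4-{[tri(propan-2-yl)silyloxy]methyl}furan-3-yl)heptan-2-yl group | [Li+].CCCCC[C@@H](Cc1cocc1CO[Si](C(C)C)(C(C)C)C(C)C)[B-]1(c2cocc2Br)OC(C)(C)C(C)(C)O1 | intermediate
11 | 2-[2,4-dibromo-3-{(2S)-1-(4-{[tri(propan-2-yl)silyloxy]methyl}furan-3-yl)heptan-2-yl}-2,3-dihydrofuran-3-yl]-4,4,5,5-tetramethyl-1,3,2-dioxaborolane (ring epimers) | CCCCC[C@@H](Cc1cocc1CO[Si](C(C)C)(C(C)C)C(C)C)C1(B2OC(C)(C)C(C)(C)O2)C(Br)OC=C1Br | intermediate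
12 | ({4-[(2S)-2-(4-bromofuran-3-yl)heptyl]furan-3-yl}methoxy)tri(propan-2-yl)silane | CCCCC[C@@H](Cc1cocc1CO[Si](C(C)C)(C(C)C)C(C)C)c1cocc1Br | intermediate
13 | (2R)-2-butyloxirane ((R)-1,2-epoxyhexane) | CCCC[C@@H]1CO1 | starting material
14 | {4-[(2S)-1-(4-{[tri(propan-2-yl)silyloxy]methyl}furan-3-yl)heptan-2-yl]furan-3-yl}lithium | CCCCC[C@@H](Cc1cocc1CO[Si](C(C)C)(C(C)C)C(C)C)c1cocc1[Li] | intermediate
15 | (2R)-1-{4-[(2S)-1-(4-{[tri(propan-2-yl)silyloxy]methyl}furan-3-yl)heptan-2-yl]furan-3-yl}hexan-2-ol | CCCCC[C@@H](Cc1cocc1CO[Si](C(C)C)(C(C)C)C(C)C)c1cocc1C[C@H](O)CCCC | intermediate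
16 | bis(endoperoxide) of 15: each furan as its 2,3,7-trioxabicyclo[2.2.1]hept-5-ene (bridgehead epimers) | CCCCC[C@@H](CC1=C(CO[Si](C(C)C)(C(C)C)C(C)C)C2OOC1O2)C1=C(C[C@H](O)CCCC)C2OOC1O2 | intermediate
17 | bis(5-hydroxy-2(5H)-furanone) from 16, carbinol still present (lactol regio- and stereoisomers; one regioisomer drawn) | CCCCC[C@@H](CC1=C(CO[Si](C(C)C)(C(C)C)C(C)C)C(O)OC1=O)C1=C(C[C@H](O)CCCC)C(O)OC1=O | intermediate
18 | 3-{(2S)-2-[2,5-dioxo-4-(2-oxohexyl)-2,5-dihydrofuran-3-yl]heptyl}-4-{[tri(propan-2-yl)silyloxy]methyl}furan-2,5-dione | CCCCC[C@@H](CC1=C(CO[Si](C(C)C)(C(C)C)C(C)C)C(=O)OC1=O)C1=C(CC(=O)CCCC)C(=O)OC1=O | intermediate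
19 | 3-{(2S)-2-[2,5-dioxo-4-(2-oxohexyl)-2,5-dihydrofuran-3-yl]heptyl}-4-(hydroxymethyl)furan-2,5-dione (CNP0537712.1) | CCCCC[C@@H](CC1=C(CO)C(=O)OC1=O)C1=C(CC(=O)CCCC)C(=O)OC1=O | target

## Step count and risks

Total step count: 6. Longest linear sequence: 6 (1 → 5 → 8 → 12 → 15 → 18 → 19).

**Step 3 (the proposed coupling).** The ring bromine may slow the attack of NBS at C2 or divert it to C5. NBS may also brominate the alkyl C–B bond or an α-position of the neutral ring A furan instead. The fallback uses known chemistry, sets out from 8 and comes back at 15. It puts the side chain on the ring B furan first and runs the coupling in its established form with a 3-furyllithium that carries no halogen. Compound 1 is lithiated (n-BuLi, Et2O, −78 °C, giving 9 as in step 3) and opened onto epoxide 13 (BF3·OEt2, −78 °C) to give (2R)-1-(4-bromofuran-3-yl)hexan-2-ol F1. Silylation (TESCl, imidazole, CH2Cl2) gives {[(2R)-1-(4-bromofuran-3-yl)hexan-2-yl]oxy}triethylsilane F2. Bromine–lithium exchange (n-BuLi, THF, −78 °C) gives (4-{(2R)-2-[(triethylsilyl)oxy]hexyl}furan-3-yl)lithium F3, which adds to 8 to give the lithium borate F4. NBS at −78 °C brominates C2 of the borate furan and triggers the 1,2-shift to the bromodihydrofuranyl boronate F5. This loses bromide and the boryl group to give the bis(furan) triethylsilyl ether F6. PPTS in MeOH removes only the secondary TES group and returns 15.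

**Step 5 (three oxidations in one flask).** The carbinol may trap a ring B lactol as an acetal, or the chromic acid stage may give mixtures or attack the silyl ether. The fallback sets out from 15 and comes back at 18. The carbinol is oxidised first with Dess–Martin periodinane to 1-{4-[(2S)-1-(4-{[tri(propan-2-yl)silyloxy]methyl}furan-3-yl)heptan-2-yl]furan-3-yl}hexan-2-one F7, so no hydroxyl is left to trap a lactol. Photooxygenation (O2, hν, tetraphenylporphyrin, CH2Cl2, −78 °C) gives the bis(endoperoxide) ketone F8. iPr2NEt opens it to the bis(hydroxybutenolide) ketone F9, which is isolated. The two lactols are then oxidised under anhydrous conditions with pyridinium chlorochromate (C5H5NH[CrO3Cl]), NaOAc and 4 Å molecular sieves in CH2Cl2 to give 18.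

**Step 6 (final unmasking).** Under acid the freed hydroxymethyl group may attack the neighbouring anhydride carbonyl and give the isomeric butenolide acid, and a primary TIPS ether needs long exposure to HF. The fallback sets out from 15 and comes back at 19. It changes the protecting group before the oxidation so that the last step is neutral. TBAF in THF gives (2R)-1-{4-[(2S)-1-[4-(hydroxymethyl)furan-3-yl]heptan-2-yl]furan-3-yl}hexan-2-ol F10. Allyl chloroformate and pyridine at −40 °C acylate the primary hydroxyl selectively to {4-[(2S)-2-{4-[(2R)-2-hydroxyhexyl]furan-3-yl}heptyl]furan-3-yl}methyl prop-2-en-1-yl carbonate F11. The one-flask oxidation of step 5 leads through the allyl carbonate bis(endoperoxide) F12 and the allyl carbonate bis(hydroxybutenolide) F13 to {4-[(2S)-2-[2,5-dioxo-4-(2-oxohexyl)-2,5-dihydrofuran-3-yl]heptyl]-2,5-dioxo-2,5-dihydrofuran-3-yl}methyl prop-2-en-1-yl carbonate F14. Pd(PPh3)4 (cat.) with PhSiH3 in CH2Cl2 at rt then removes the allyl carbonate and gives 19.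

## Further compounds

F1 | step 3 | (2R)-1-(4-bromofuran-3-yl)hexan-2-ol | CCCC[C@@H](O)Cc1cocc1Br
F2 | step 3 | {[(2R)-1-(4-bromofuran-3-yl)hexan-2-yl]oxy}triethylsilane | CCCC[C@@H](O[Si](CC)(CC)CC)Cc1cocc1Br
F3 | step 3 | (4-{(2R)-2-[(triethylsilyl)oxy]hexyl}furan-3-yl)lithium | CCCC[C@@H](O[Si](CC)(CC)CC)Cc1cocc1[Li]
F4 | step 3 | lithium borate from 8 and F3 (boron carries pinacolato, the heptan-2-yl group of 8 and the furyl group of F3) | [Li+].CCCCC[C@@H](Cc1cocc1CO[Si](C(C)C)(C(C)C)C(C)C)[B-]1(c2cocc2C[C@H](O[Si](CC)(CC)CC)CCCC)OC(C)(C)C(C)(C)O1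
F5 | step 3 | 2-[2-bromo-3-{(2S)-1-(4-{[tri(propan-2-yl)silyloxy]methyl}furan-3-yl)heptan-2-yl}-4-{(2R)-2-[(triethylsilyl)oxy]hexyl}-2,3-dihydrofuran-3-yl]-4,4,5,5-tetramethyl-1,3,2-dioxaborolane (ring epimers) | CCCCC[C@@H](Cc1cocc1CO[Si](C(C)C)(C(C)C)C(C)C)C1(B2OC(C)(C)C(C)(C)O2)C(Br)OC=C1C[C@H](O[Si](CC)(CC)CC)CCCC
F6 | step 3 | triethylsilyl ether of 15 | CCCCC[C@@H](Cc1cocc1CO[Si](C(C)C)(C(C)C)C(C)C)c1cocc1C[C@H](O[Si](CC)(CC)CC)CCCC
F7 | step 5 | 1-{4-[(2S)-1-(4-{[tri(propan-2-yl)silyloxy]methyl}furan-3-yl)heptan-2-yl]furan-3-yl}hexan-2-one | CCCCC[C@@H](Cc1cocc1CO[Si](C(C)C)(C(C)C)C(C)C)c1cocc1CC(=O)CCCC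
F8 | step 5 | bis(endoperoxide) of F7 (bridgehead epimers) | CCCCC[C@@H](CC1=C(CO[Si](C(C)C)(C(C)C)C(C)C)C2OOC1O2)C1=C(CC(=O)CCCC)C2OOC1O2
F9 | step 5 | bis(5-hydroxy-2(5H)-furanone) ketone from F8 (one lactol regioisomer drawn) | CCCCC[C@@H](CC1=C(CO[Si](C(C)C)(C(C)C)C(C)C)C(O)OC1=O)C1=C(CC(=O)CCCC)C(O)OC1=O
F10 | step 6 | (2R)-1-{4-[(2S)-1-[4-(hydroxymethyl)furan-3-yl]heptan-2-yl]furan-3-yl}hexan-2-ol | CCCCC[C@@H](Cc1cocc1CO)c1cocc1C[C@H](O)CCCC
F11 | step 6 | {4-[(2S)-2-{4-[(2R)-2-hydroxyhexyl]furan-3-yl}heptyl]furan-3-yl}methyl prop-2-en-1-yl carbonate | CCCCC[C@@H](Cc1cocc1COC(=O)OCC=C)c1cocc1C[C@H](O)CCCC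
F12 | step 6 | bis(endoperoxide) of F11 (bridgehead epimers) | CCCCC[C@@H](CC1=C(COC(=O)OCC=C)C2OOC1O2)C1=C(C[C@H](O)CCCC)C2OOC1O2
F13 | step 6 | bis(5-hydroxy-2(5H)-furanone) from F12 (one lactol regioisomer drawn) | CCCCC[C@@H](CC1=C(COC(=O)OCC=C)C(O)OC1=O)C1=C(C[C@H](O)CCCC)C(O)OC1=O
F14 | step 6 | {4-[(2S)-2-[2,5-dioxo-4-(2-oxohexyl)-2,5-dihydrofuran-3-yl]heptyl]-2,5-dioxo-2,5-dihydrofuran-3-yl}methyl prop-2-en-1-yl carbonate | CCCCC[C@@H](CC1=C(COC(=O)OCC=C)C(=O)OC1=O)C1=C(CC(=O)CCCC)C(=O)OC1=O
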